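**Strategy.** Ring atoms: C1 ketone, C2 (bearing the C7 CH2O ester), C3, C4 (ring tiglate), C5 (isopropyl), C6 (hydroxyl). The route rests on cutting C4–C5: a carbinol carbon next to a carbon with a three-carbon branch is the retron of a carbonyl-ene reaction, and the C1(=O)–C2=C3–C4(O) unit of the ring is a cis-ene-1,4-dicarbonyl, that is, an opened furan. A 2,3-disubstituted furan carrying the C6 silyloxy stereocentre and a 2-methylpropenyl group is oxidised to a (Z)-4-oxo-2-enal; Me2AlCl then closes the cyclohexenone in one operation, forming C4–C5, the C4 hydroxyl, two stereocentres and the isopropenyl precursor of the isopropyl group.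

Key step: step 6

Remark on the chemistry: the sense of induction of (+)-MIB in step 3 is taken from the dialkylzinc precedent (delivery to the Re face of the aldehyde). Should a configurational check of 9 show the opposite, the enantiomeric ligand is used and nothing else changes.

**Step 1**
Reactants: 1 furan-3-ylmethanol; 2 N,N-dimethylformamide
Product: 4 3-(hydroxymethyl)furan-2-carbaldehyde, via C2-lithiated lithium alkoxide 3 (not isolated)
Conditions: n-BuLi (2.2 equiv), THF, −78 → 0 °C; then 2, −78 °C → rt; H2O
Reagents that add atoms: N,N-dimethylformamide 2 (CN(C)C=O)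
Why: Alkoxide-directed lithiation places the second equivalent of n-BuLi at the furan α-carbon next to the CH2OLi group, and formylation of this aryllithium with DMF should give the 2,3-disubstituted furan; no stereocentre is formed.

**Step 2**
Reactants: 4 3-(hydroxymethyl)furan-2-carbaldehyde; 5 tigloyl chloride
Product: 6 (2-formylfuran-3-yl)methyl (E)-2-methylbut-2-enoate
Conditions: 5 (1.2 equiv), Et3N, DMAP (cat.), CH2Cl2, 0 °C
Reagents that add atoms: tigloyl chloride 5 (C/C=C(\C)C(Cl)=O)
Why: DMAP-catalysed acylation of the only hydroxyl group with an acid chloride should install the C7 tiglate, whose (E) geometry is the stable one and is retained.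

**Step 3**
Reactants: 6 (2-formylfuran-3-yl)methyl (E)-2-methylbut-2-enoate; 7 (2-methylprop-1-enyl)magnesium bromide
Product: 9 {2-[(1R)-1-hydroxy-3-methylbut-2-enyl]furan-3-yl}methyl (E)-2-methylbut-2-enoate, via bis(2-methylprop-1-enyl)zinc 8 (not isolated)
Conditions: 7 (2.4 equiv), ZnCl2 (1.2 equiv), THF → toluene, N,N,N',N'-tetraethylethylenediamine; then (+)-MIB (10 mol %), 6, toluene–hexane, 0 °C; aq. NH4Cl
Reagents that add atoms: (2-methylprop-1-enyl)magnesium bromide 7 (CC(C)=C[Mg]Br)
Why: Amino-alcohol-catalysed enantioselective addition of an alkenylzinc reagent to a furaldehyde: under (+)-MIB catalysis the 2-methylpropenyl group should be delivered to the Re face, setting the (R)-carbinol that becomes C6, while the ester is inert to organozinc species.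

**Step 4**
Reactants: 9 {2-[(1R)-1-hydroxy-3-methylbut-2-enyl]furan-3-yl}methyl (E)-2-methylbut-2-enoate
Product: 10 {2-[(1R)-1-(tert-butyldimethylsilyloxy)-3-methylbut-2-enyl]furan-3-yl}methyl (E)-2-methylbut-2-enoate
Conditions: TBSCl, imidazole, DMF, rt
Reagents that add atoms: tert-butyldimethylsilyl chloride (CC(C)(C)[Si](C)(C)Cl)
Why: Standard silylation under base-buffered conditions protects the C6 oxygen, so that step 5 stops at the open-chain ene-dicarbonyl instead of an Achmatowicz pyranone lactol and step 8 touches only C4; the stereocentre is not involved.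

**Step 5**
Reactants: 10 {2-[(1R)-1-(tert-butyldimethylsilyloxy)-3-methylbut-2-enyl]furan-3-yl}methyl (E)-2-methylbut-2-enoate
Product: 11 (2Z)-2-[(2R)-2-(tert-butyldimethylsilyloxy)-4-methylpent-3-enoyl]-4-oxobut-2-enyl (E)-2-methylbut-2-enoate
Conditions: NBS (1.05 equiv), NaHCO3, acetone–H2O (10:1), −20 °C; crude product used at once
Reagents that add atoms: water (O)
Why: Oxidative furan ring opening (the non-rearranging counterpart of the Achmatowicz reaction): bromonium attack at the free furan α-carbon, addition of water and loss of bromide should unveil the 4-oxo-2-enal with the cis (Z) geometry inherited from the ring, the electron-rich furan reacting faster than the trisubstituted alkene at low temperature.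

**Step 6**
Reactants: 11 (2Z)-2-[(2R)-2-(tert-butyldimethylsilyloxy)-4-methylpent-3-enoyl]-4-oxobut-2-enyl (E)-2-methylbut-2-enoate
Product: 12 [(3R,4S,5R)-5-(tert-butyldimethylsilyloxy)-3-hydroxy-6-oxo-4-(prop-1-en-2-yl)cyclohex-1-en-1-yl]methyl (E)-2-methylbut-2-enoate
Conditions: Me2AlCl (1.5 equiv), CH2Cl2, −78 → −40 °C; 1 M HCl quench
Reagents that add atoms: none
Why: Me2AlCl activates the aldehyde of 11, whose carbon (C4) is attacked by the unsubstituted alkene carbon (C5) while a methyl hydrogen of the isopropylidene group passes to the carbonyl oxygen through a six-membered, asynchronous ene transition state (intramolecular carbonyl-ene reaction; the closest known case is the Lewis-acid cyclization of citronellal to isopulegol). The cyclohexenone ring closes in a 6-exo-trig mode with respect to the aldehyde, the cis C2=C3 bond holding C4 within reach of C5. C5 is controlled by the C6 stereocentre: allylic 1,3-strain places the C6–H bond in the plane of the trisubstituted alkene, so the ketone-tethered aldehyde should add to the face that leaves the silyloxy group and the nascent isopropenyl group trans and both equatorial. C4 is controlled by the chair-like ene transition state, in which the aluminium-bound oxygen should sit pseudo-equatorial and therefore trans to the isopropenyl group, as in isopulegol. The step needs aldehyde-over-ketone selectivity and survival of the cis geometry: the ketone cannot reach the alkene without forming a three-membered ring, the aldehyde is the more electrophilic carbonyl, and Me2AlCl at −78 °C is a non-protic Lewis acid that also scavenges adventitious acid.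

**Step 7**
Reactants: 12 [(3R,4S,5R)-5-(tert-butyldimethylsilyloxy)-3-hydroxy-6-oxo-4-(prop-1-en-2-yl)cyclohex-1-en-1-yl]methyl (E)-2-methylbut-2-enoate
Product: 13 [(3R,4S,5R)-5-(tert-butyldimethylsilyloxy)-3-hydroxy-6-oxo-4-(propan-2-yl)cyclohex-1-en-1-yl]methyl (E)-2-methylbut-2-enoate
Conditions: H2 (1 atm), RhCl(PPh3)3 (5 mol %), benzene, rt
Reagents that add atoms: none
Why: Homogeneous hydrogenation with RhCl(PPh3)3 should reduce only the unhindered 1,1-disubstituted alkene and leave the trisubstituted, conjugated enone and tiglate alkenes untouched, as in carvone to carvotanacetone; no stereocentre is created or changed.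

**Step 8**
Reactants: 13 [(3R,4S,5R)-5-(tert-butyldimethylsilyloxy)-3-hydroxy-6-oxo-4-(propan-2-yl)cyclohex-1-en-1-yl]methyl (E)-2-methylbut-2-enoate; 14 tiglic acid
Product: 15 [(3S,4S,5R)-5-(tert-butyldimethylsilyloxy)-6-oxo-4-(propan-2-yl)-3-{[(E)-2-methylbut-2-enoyl]oxy}cyclohex-1-en-1-yl]methyl (E)-2-methylbut-2-enoate
Conditions: 14 (2 equiv), PPh3, DIAD, toluene, 0 °C → rt
Reagents that add atoms: tiglic acid 14 (C/C=C(\C)C(=O)O)
Why: Mitsunobu esterification: the equatorial, allylic C4 hydroxyl is activated as its oxyphosphonium salt and displaced by tiglate in an SN2 process with inversion, which should install the second tiglate cis to the isopropyl group in the same operation.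

**Step 9**
Reactants: 15 [(3S,4S,5R)-5-(tert-butyldimethylsilyloxy)-6-oxo-4-(propan-2-yl)-3-{[(E)-2-methylbut-2-enoyl]oxy}cyclohex-1-en-1-yl]methyl (E)-2-methylbut-2-enoate
Product: 16 [(3S,4R,5R)-5-hydroxy-6-oxo-4-(propan-2-yl)-3-{[(E)-2-methylbut-2-enoyl]oxy}cyclohex-1-en-1-yl]methyl (E)-2-methylbut-2-enoate (CNP0326914.1)
Conditions: HF·pyridine, THF–pyridine, 0 °C → rt
Reagents that add atoms: none
Why: Fluoride-mediated desilylation under mildly acidic conditions should free the C6 hydroxyl while sparing both tiglates and the base-sensitive α-hydroxy ketone, and no stereocentre is touched.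

**Compound list**

1 | furan-3-ylmethanol | OCc1ccoc1 | starting material
2 | N,N-dimethylformamide | CN(C)C=O | starting material
3 | lithium (2-lithiofuran-3-yl)methanolate | [Li]OCc1ccoc1[Li] | intermediate
4 | 3-(hydroxymethyl)furan-2-carbaldehyde | O=Cc1occc1CO | intermediate
5 | tigloyl chloride, (E)-2-methylbut-2-enoyl chloride | C/C=C(\C)C(Cl)=O | starting material
6 | (2-formylfuran-3-yl)methyl (E)-2-methylbut-2-enoate | C/C=C(\C)C(=O)OCc1ccoc1C=O | intermediate
7 | (2-methylprop-1-enyl)magnesium bromide | CC(C)=C[Mg]Br | starting material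
8 | bis(2-methylprop-1-enyl)zinc | CC(C)=C[Zn]C=C(C)C | intermediate
9 | {2-[(1R)-1-hydroxy-3-methylbut-2-enyl]furan-3-yl}methyl (E)-2-methylbut-2-enoate | C/C=C(\C)C(=O)OCc1ccoc1[C@H](O)C=C(C)C | intermediate
10 | {2-[(1R)-1-(tert-butyldimethylsilyloxy)-3-methylbut-2-enyl]furan-3-yl}methyl (E)-2-methylbut-2-enoate | C/C=C(\C)C(=O)OCc1ccoc1[C@H](O[Si](C)(C)C(C)(C)C)C=C(C)C | intermediate
11 | (2Z)-2-[(2R)-2-(tert-butyldimethylsilyloxy)-4-methylpent-3-enoyl]-4-oxobut-2-enyl (E)-2-methylbut-2-enoate | O=C/C=C(/COC(=O)/C(C)=C/C)C(=O)[C@H](O[Si](C)(C)C(C)(C)C)C=C(C)C | intermediate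
12 | [(3R,4S,5R)-5-(tert-butyldimethylsilyloxy)-3-hydroxy-6-oxo-4-(prop-1-en-2-yl)cyclohex-1-en-1-yl]methyl (E)-2-methylbut-2-enoate (hydroxyl trans to isopropenyl, isopropenyl trans to silyloxy) | C/C=C(\C)C(=O)OCC1=C[C@@H](O)[C@H](C(C)=C)[C@@H](O[Si](C)(C)C(C)(C)C)C1=O | intermediate
13 | [(3R,4S,5R)-5-(tert-butyldimethylsilyloxy)-3-hydroxy-6-oxo-4-(propan-2-yl)cyclohex-1-en-1-yl]methyl (E)-2-methylbut-2-enoate | C/C=C(\C)C(=O)OCC1=C[C@@H](O)[C@H](C(C)C)[C@@H](O[Si](C)(C)C(C)(C)C)C1=O | intermediate
14 | tiglic acid, (E)-2-methylbut-2-enoic acid | C/C=C(\C)C(=O)O | starting material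
15 | [(3S,4S,5R)-5-(tert-butyldimethylsilyloxy)-6-oxo-4-(propan-2-yl)-3-{[(E)-2-methylbut-2-enoyl]oxy}cyclohex-1-en-1-yl]methyl (E)-2-methylbut-2-enoate | C/C=C(\C)C(=O)OCC1=C[C@H](OC(=O)/C(C)=C/C)[C@H](C(C)C)[C@@H](O[Si](C)(C)C(C)(C)C)C1=O | intermediate
16 | [(3S,4R,5R)-5-hydroxy-6-oxo-4-(propan-2-yl)-3-{[(E)-2-methylbut-2-enoyl]oxy}cyclohex-1-en-1-yl]methyl (E)-2-methylbut-2-enoate (ring tiglate cis to isopropyl, hydroxyl trans to isopropyl) | C/C=C(\C)C(=O)OCC1=C[C@H](OC(=O)/C(C)=C/C)[C@H](C(C)C)[C@@H](O)C1=O | target

**Step count and risks**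

Total step count: 9. Longest linear sequence: 9 steps (1 → 16).

Steps most likely to fail:

Step 6 (key step). The cis-ene-dicarbonyl unit may isomerize to the trans geometry under the Lewis acid before the ring closes. The developing tertiary cation may be captured instead of losing a proton cleanly. Facial discrimination at the aldehyde may be weak. The fallback sets out from 11 and returns to the route at 13. SnCl4 (CH2Cl2, −78 °C) should close the same C4–C5 bond by a stepwise Prins cyclization in which chloride captures the tertiary cation, giving [(3R,4S,5R)-5-(tert-butyldimethylsilyloxy)-4-(2-chloropropan-2-yl)-3-hydroxy-6-oxocyclohex-1-en-1-yl]methyl (E)-2-methylbut-2-enoate F1. Radical dechlorination (Bu3SnH, AIBN, toluene, 80 °C) should then give 13 directly, so that 12 and step 7 are bypassed.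

Step 8. Displacement at the menthol-like carbinol by the weakly acidic tiglic acid may be slow, which would open the way to elimination toward a dienone (and aromatization) or to esterification with retention. The fallback sets out from 13 and returns at 15, separating inversion from acylation. A Mitsunobu reaction with the more acidic chloroacetic acid (PPh3, DIAD, toluene) should give the inverted chloroacetate [(3S,4S,5R)-5-(tert-butyldimethylsilyloxy)-3-(chloroacetoxy)-6-oxo-4-(propan-2-yl)cyclohex-1-en-1-yl]methyl (E)-2-methylbut-2-enoate F2. Thiourea and NaHCO3 in EtOH should remove the chloroacetyl group selectively to give the cis alcohol [(3S,4S,5R)-5-(tert-butyldimethylsilyloxy)-3-hydroxy-6-oxo-4-(propan-2-yl)cyclohex-1-en-1-yl]methyl (E)-2-methylbut-2-enoate F3. Acylation of F3 with 5 (Et3N, DMAP, CH2Cl2) leads to 15.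

Step 5. The brominating agent may attack the trisubstituted alkene in competition with the furan, and the product may undergo cis-to-trans isomerization during work-up. The fallback sets out from 10 and returns at 11. Anodic methoxylation (undivided cell, carbon anode, MeOH, Et4NOTs, −20 °C), which is selective for the most easily oxidised π-system, should give {2-[(1R)-1-(tert-butyldimethylsilyloxy)-3-methylbut-2-enyl]-2,5-dimethoxy-2,5-dihydrofuran-3-yl}methyl (E)-2-methylbut-2-enoate F4 as a mixture of acetal diastereomers. Mild hydrolysis (acetone–H2O, PPTS cat., 0 °C) should then release 11.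

**Further compounds**

F1 | step 6 | [(3R,4S,5R)-5-(tert-butyldimethylsilyloxy)-4-(2-chloropropan-2-yl)-3-hydroxy-6-oxocyclohex-1-en-1-yl]methyl (E)-2-methylbut-2-enoate | C/C=C(\C)C(=O)OCC1=C[C@@H](O)[C@H](C(C)(C)Cl)[C@@H](O[Si](C)(C)C(C)(C)C)C1=O
F2 | step 8 | [(3S,4S,5R)-5-(tert-butyldimethylsilyloxy)-3-(chloroacetoxy)-6-oxo-4-(propan-2-yl)cyclohex-1-en-1-yl]methyl (E)-2-methylbut-2-enoate | C/C=C(\C)C(=O)OCC1=C[C@H](OC(=O)CCl)[C@H](C(C)C)[C@@H](O[Si](C)(C)C(C)(C)C)C1=O
F3 | step 8 | [(3S,4S,5R)-5-(tert-butyldimethylsilyloxy)-3-hydroxy-6-oxo-4-(propan-2-yl)cyclohex-1-en-1-yl]methyl (E)-2-methylbut-2-enoate | C/C=C(\C)C(=O)OCC1=C[C@H](O)[C@H](C(C)C)[C@@H](O[Si](C)(C)C(C)(C)C)C1=O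
F4 | step 5 | {2-[(1R)-1-(tert-butyldimethylsilyloxy)-3-methylbut-2-enyl]-2,5-dimethoxy-2,5-dihydrofuran-3-yl}methyl (E)-2-methylbut-2-enoate | C/C=C(\C)C(=O)OCC1=CC(OC)OC1(OC)[C@H](O[Si](C)(C)C(C)(C)C)C=C(C)C
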